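**Retrosynthetic overview**
1. Target 30 ⇐ acid release of the 10,14-diol from the ten-membered (Z)-enone 28; transannular hemiketalisation closes the tetrahydrofuran ring last and fixes C3.
2. Ten-membered ring ⇐ carbonylative B-alkyl Suzuki macrocyclisation of the iodoalkene/alkylborane 25 (C2–C3 and C3–C4 bonds, C3 from CO); this is the new step.
3. (Z)-Iodoalkene ⇐ Stork–Zhao olefination of the C5 aldehyde; the α-methylene lactone is masked as its PhSH adduct for the palladium step.
4. cis-Lactone with the C6/C7/C8 triad ⇐ indium Barbier coupling of aldehyde 9 (fragment A) with (Z)-bromide 14 (fragment B), then acylation and lactonisation.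
5. Fragment A ⇐ Sharpless epoxidation (C10); fragment B ⇐ (R)-solketal (C6). Ring order: lactone, then ten-membered carbocycle, then tetrahydrofuran hemiketal.

Assumption: atoms are located by germacranolide numbering of the target (C1–C10 ring, C11–C13 lactone, C14 = CH2OH, C15 = ring methyl); the SMILES is read as 3S,6S,7R,8R,10R,2′R with a 4Z alkene and a cis-fused 6,12-lactone; 1, 10, 12 and 17 are purchased.

**Step 1**
Reactants: 1 3-bromobut-3-en-1-ol
Product: 2 [(3-bromobut-3-en-1-yl)oxy](tert-butyl)diphenylsilane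
Conditions: TBDPSCl, imidazole, CH2Cl2, 0 °C → rt
Reagents that add atoms: tert-butyldiphenylsilyl chloride, CC(C)(C)[Si](Cl)(c1ccccc1)c1ccccc1
Why: Imidazole-promoted O-silylation (silyl ether protection) of the primary alcohol gives a group that survives the organolithium, titanium and ylide steps.

**Step 2**
Reactants: 2 [(3-bromobut-3-en-1-yl)oxy](tert-butyl)diphenylsilane
Product: 4 4-[(tert-butyldiphenylsilyl)oxy]-2-methylidenebutan-1-ol, via vinyllithium 3 (not isolated)
Conditions: t-BuLi (2.1 equiv), Et2O, −78 °C; (CH2O)n, −78 → 0 °C; H2O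
Reagents that add atoms: paraformaldehyde (formaldehyde source), C=O
Why: Bromine–lithium exchange followed by 1,2-addition of the vinyllithium to formaldehyde (hydroxymethylation) gives the 2-substituted allylic alcohol needed for directed epoxidation.

**Step 3**
Reactants: 4 4-[(tert-butyldiphenylsilyl)oxy]-2-methylidenebutan-1-ol
Product: 5 [(2R)-2-{2-[(tert-butyldiphenylsilyl)oxy]ethyl}oxiran-2-yl]methanol
Conditions: Ti(OiPr)4 (10 mol %), D-(−)-diethyl tartrate (12 mol %), t-BuOOH, 4 Å MS, CH2Cl2, −20 °C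
Reagents that add atoms: tert-butyl hydroperoxide, CC(C)(C)OO
Why: Sharpless asymmetric epoxidation; by analogy with 2-methylallyl alcohol (L-(+)-tartrate gives the (S)-glycidol), the D-(−)-tartrate catalyst delivers oxygen to the face that gives the (2R)-epoxide, which sets the future C10 quaternary centre.

**Step 4**
Reactants: 5 [(2R)-2-{2-[(tert-butyldiphenylsilyl)oxy]ethyl}oxiran-2-yl]methanol
Product: 6 (2S)-2-{2-[(tert-butyldiphenylsilyl)oxy]ethyl}but-3-ene-1,2-diol
Conditions: Me3S+ I− (4 equiv), n-BuLi (4 equiv), THF, −10 °C → rt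
Reagents that add atoms: trimethylsulfonium iodide, C[S+](C)C.[I-]
Why: One-carbon homologation of an epoxide to an allylic alcohol with dimethylsulfonium methylide (attack at the epoxide CH2, then elimination of dimethyl sulfide) builds the C1=C2 vinyl group without touching the C10–O bond, and a competing Payne shift is degenerate and leads to the same enantiomer.

**Step 5**
Reactants: 6 (2S)-2-{2-[(tert-butyldiphenylsilyl)oxy]ethyl}but-3-ene-1,2-diol
Product: 7 tert-butyl{2-[(4S)-4-ethenyl-2,2-dimethyl-1,3-dioxolan-4-yl]ethoxy}diphenylsilane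
Conditions: 2,2-dimethoxypropane, PPTS (cat.), CH2Cl2, rt
Reagents that add atoms: 2,2-dimethoxypropane, COC(C)(C)OC
Why: Acid-catalysed transketalisation (acetonide formation) masks the tertiary C10 hydroxyl, which would otherwise make the derived β-hydroxy aldehyde prone to retro-aldol cleavage.

**Step 6**
Reactants: 7 tert-butyl{2-[(4S)-4-ethenyl-2,2-dimethyl-1,3-dioxolan-4-yl]ethoxy}diphenylsilane
Product: 8 2-[(4S)-4-ethenyl-2,2-dimethyl-1,3-dioxolan-4-yl]ethan-1-ol
Conditions: Bu4NF, THF, 0 °C → rt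
Reagents that add atoms: none
Why: Fluoride-mediated desilylation frees the C8 primary alcohol while the acetonide and the vinyl group are inert.

**Step 7**
Reactants: 8 2-[(4S)-4-ethenyl-2,2-dimethyl-1,3-dioxolan-4-yl]ethan-1-ol
Product: 9 [(4S)-4-ethenyl-2,2-dimethyl-1,3-dioxolan-4-yl]acetaldehyde (fragment A)
Conditions: Dess–Martin periodinane, CH2Cl2, 0 °C → rt
Reagents that add atoms: none
Why: Dess–Martin oxidation gives the C8 aldehyde under non-basic conditions, so the β-alkoxy aldehyde does not eliminate; it is used at once.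

**Step 8**
Reactants: 10 [(4R)-2,2-dimethyl-1,3-dioxolan-4-yl]methanol ((R)-solketal)
Product: 11 (4S)-2,2-dimethyl-1,3-dioxolane-4-carbaldehyde
Conditions: Dess–Martin periodinane, CH2Cl2, 0 °C → rt
Reagents that add atoms: none
Why: Dess–Martin oxidation of the chiral-pool alcohol leaves the stereocentre (future C6) untouched; only its CIP descriptor changes from R to S.

**Step 9**
Reactants: 11 (4S)-2,2-dimethyl-1,3-dioxolane-4-carbaldehyde; 12 methyl acrylate (excess)
Product: 13 methyl 2-{[(4S)-2,2-dimethyl-1,3-dioxolan-4-yl](hydroxy)methyl}prop-2-enoate (both carbinol epimers)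
Conditions: DABCO (0.5 equiv), neat, rt, 5 d
Reagents that add atoms: none
Why: Morita–Baylis–Hillman reaction joins C7 to the acrylate carbon C11; the new carbinol centre is irrelevant because it becomes sp2 in the next step.

**Step 10**
Reactants: 13 methyl 2-{[(4S)-2,2-dimethyl-1,3-dioxolan-4-yl](hydroxy)methyl}prop-2-enoate
Product: 14 methyl (2Z)-2-(bromomethyl)-3-[(4R)-2,2-dimethyl-1,3-dioxolan-4-yl]prop-2-enoate (fragment B)
Conditions: N-bromosuccinimide, Me2S, CH2Cl2, 0 °C → rt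
Reagents that add atoms: N-bromosuccinimide, O=C1CCC(=O)N1Br
Why: Corey–Kim-type activation and SN2′ bromide delivery converts the Baylis–Hillman alcohol into the allylic bromide with the usual Z geometry (ester trans to the dioxolanyl group) under neutral conditions that keep the acetonide.

**Step 11**
Reactants: 9 [(4S)-4-ethenyl-2,2-dimethyl-1,3-dioxolan-4-yl]acetaldehyde; 14 methyl (2Z)-2-(bromomethyl)-3-[(4R)-2,2-dimethyl-1,3-dioxolan-4-yl]prop-2-enoate
Product: 16 methyl (3R,4R)-3-[(4R)-2,2-dimethyl-1,3-dioxolan-4-yl]-5-[(4S)-4-ethenyl-2,2-dimethyl-1,3-dioxolan-4-yl]-4-hydroxy-2-methylidenepentanoate, via allylindium dibromide 15 (not isolated)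
Conditions: In powder (1.5 equiv), THF/H2O 1:1, rt
Reagents that add atoms: none
Why: Indium Barbier 2-(alkoxycarbonyl)allylation: the γ-carbon (C7) of the (Z)-allylindium adds to the aldehyde through a chair transition state that gives the 7,8-syn (crotylation sense) adduct, and the aldehyde approaches C7 anti to the dioxolane C5–C6 bond with H6 eclipsing the alkene (A(1,3) control), so C7 and C8 are set relative to the solketal-derived C6 as the anti,anti triad that corresponds to the cis-lactone.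

**Step 12**
Reactants: 16 (Barbier adduct); 17 (2R)-2-methylbutanoic acid
Product: 18 methyl (3R,4R)-3-[(4R)-2,2-dimethyl-1,3-dioxolan-4-yl]-5-[(4S)-4-ethenyl-2,2-dimethyl-1,3-dioxolan-4-yl]-2-methylidene-4-{[(2R)-2-methylbutanoyl]oxy}pentanoate
Conditions: dicyclohexylcarbodiimide, DMAP (cat.), CH2Cl2, 0 °C → rt
Reagents that add atoms: none
Why: Steglich esterification acylates the only free hydroxyl (C8) straight after the Barbier step, which differentiates O8 from O6 and blocks 8,12-lactonisation; the α-alkyl acid does not racemise under these conditions.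

**Step 13**
Reactants: 18 (C8 ester)
Product: 20 (1R,3S)-3-hydroxy-3-(hydroxymethyl)-1-[(2R,3R)-2-(hydroxymethyl)-4-methylidene-5-oxooxolan-3-yl]pent-4-en-1-yl (2R)-2-methylbutanoate, via tetraol methyl ester 19 (not isolated)
Conditions: AcOH/H2O 4:1, 45 °C; then TsOH·H2O (5 mol %), CH2Cl2, rt
Reagents that add atoms: none
Why: Acid hydrolysis of both acetonides followed by acid-catalysed lactonisation of the C6 hydroxyl onto the methyl ester (five-membered ring favoured over the six-membered alternative from O5) closes the cis-fused α-methylene-γ-butyrolactone without touching C6, C7 or C8.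

**Step 14**
Reactants: 20 (lactone triol)
Product: 21 (1R)-2-[(4S)-4-ethenyl-2,2-dimethyl-1,3-dioxolan-4-yl]-1-[(2R,3R)-2-(hydroxymethyl)-4-methylidene-5-oxooxolan-3-yl]ethyl (2R)-2-methylbutanoate
Conditions: 2,2-dimethoxypropane, PPTS (cat.), acetone, rt; aqueous work-up
Reagents that add atoms: 2,2-dimethoxypropane, COC(C)(C)OC
Why: Selective acetonide formation on the 10,14-diol (the only 1,2-diol) re-protects the tertiary and neopentyl hydroxyls and leaves only the C5 primary alcohol free.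

**Step 15**
Reactants: 21 (acetonide lactone alcohol)
Product: 22 (1R)-2-[(4S)-4-ethenyl-2,2-dimethyl-1,3-dioxolan-4-yl]-1-[(2R,3R)-2-(hydroxymethyl)-5-oxo-4-[(phenylsulfanyl)methyl]oxolan-3-yl]ethyl (2R)-2-methylbutanoate (C11 epimers)
Conditions: PhSH, Et3N (cat.), CH2Cl2, 0 °C → rt
Reagents that add atoms: thiophenol, Sc1ccccc1
Why: Thia-Michael addition masks the α-methylene lactone, which would otherwise undergo ylide addition, hydroboration or intramolecular Heck insertion in the next three steps; the new C11 centre is removed again in step 19.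

**Step 16**
Reactants: 22 (sulfide alcohol)
Product: 23 (1R)-2-[(4S)-4-ethenyl-2,2-dimethyl-1,3-dioxolan-4-yl]-1-[(2R,3R)-2-formyl-5-oxo-4-[(phenylsulfanyl)methyl]oxolan-3-yl]ethyl (2R)-2-methylbutanoate
Conditions: Dess–Martin periodinane, CH2Cl2, 0 °C
Reagents that add atoms: none
Why: Dess–Martin oxidation gives the C5 aldehyde without oxidising the sulfide and without base, so the α-acyloxy centre C6 is not epimerised.

**Step 17**
Reactants: 23 (C5 aldehyde)
Product: 24 (1R)-2-[(4S)-4-ethenyl-2,2-dimethyl-1,3-dioxolan-4-yl]-1-[(2R,3R)-2-[(1Z)-2-iodoprop-1-en-1-yl]-5-oxo-4-[(phenylsulfanyl)methyl]oxolan-3-yl]ethyl (2R)-2-methylbutanoate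
Conditions: EtPPh3I, n-BuLi, THF, rt; I2, −78 °C; NaN(SiMe3)2, −20 °C; then 23, −78 → −20 °C
Reagents that add atoms: ethyltriphenylphosphonium iodide, CC[P+](c1ccccc1)(c1ccccc1)c1ccccc1.[I-]; iodine, II
Why: Stork–Zhao olefination with the α-iodo ylide gives the (Z)-2-iodoalkene (iodine cis to C6), which fixes the 4Z geometry and supplies C4 and C15; the aldehyde reacts far faster than the esters at −78 °C.

**Step 18**
Reactants: 24 (iodoalkene with the C10 vinyl group)
Product: 26 (4Z,6S,7R,8R,10R)-10,14-(isopropylidenedioxy)-8-[(2R)-2-methylbutanoyloxy]-3-oxo-13-(phenylsulfanyl)-11,13-dihydrogermacr-4-en-6,12-olide (C11 epimers), via B-alkyl-9-BBN borane 25 (not isolated)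
Conditions: 9-BBN (1.5 equiv), THF, 0 °C → rt; then syringe-pump addition (10 h) to Pd(PPh3)4 (10 mol %), K3PO4 (3 equiv), CO (1 atm), THF/DMF 5:1, 50 °C, 2 mM
Reagents that add atoms: carbon monoxide, [C-]#[O+]
Why: Proposed new method: an intramolecular carbonylative B-alkyl Suzuki–Miyaura coupling that closes the ten-membered enone: zerovalent palladium inserts into the C–I bond with retention of the Z geometry, CO inserts before the slow base-assisted transmetalation of the tethered B-alkyl-9-BBN, and the acyl–palladium then takes up the alkyl group intramolecularly and reductively eliminates to forge C2–C3 and C3–C4 with C3 from CO, while CO-free coupling is disfavoured because it would give a strained nine-membered ring and the Heck pathway is blocked by the masked lactone; the closest known reaction types are the intermolecular carbonylative coupling of 9-alkyl-9-BBN reagents with iodoalkenes and CO-free B-alkyl Suzuki macrocyclisations.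

**Step 19**
Reactants: 26 (macrocyclic sulfide)
Product: 28 (4Z,6S,7R,8R,10R)-10,14-(isopropylidenedioxy)-8-[(2R)-2-methylbutanoyloxy]-3-oxogermacra-4,11(13)-dien-6,12-olide, via sulfoxide 27 (not isolated)
Conditions: mCPBA (1.05 equiv), CH2Cl2, −78 °C; then PhMe, 100 °C
Reagents that add atoms: none
Why: Sulfide oxidation and thermal sulfoxide syn-elimination regenerate the exocyclic methylene regiospecifically, because the only β-hydrogen is H11; the electron-poor enone alkene is not epoxidised at −78 °C.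

**Step 20**
Reactants: 28 (macrocyclic enone acetonide)
Product: 30 (3S,4Z,6S,7R,8R,10R)-3,10-epoxy-3,14-dihydroxy-8-[(2R)-2-methylbutanoyloxy]germacra-4,11(13)-dien-6,12-olide (target), via seco keto diol 29 (not isolated)
Conditions: AcOH/THF/H2O 3:1:1, 40 °C
Reagents that add atoms: none
Why: Acetonide hydrolysis releases the 10,14-diol and the tertiary C10 hydroxyl adds across the ring to the C3 ketone (hemiketalisation) under thermodynamic control; C3 is fixed as S by C10 because only the cis-bridged tetrahydrofuran is geometrically possible.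

**Compound list**
1 | 3-bromobut-3-en-1-ol | OCCC(Br)=C | starting material
2 | [(3-bromobut-3-en-1-yl)oxy](tert-butyl)diphenylsilane | C=C(Br)CCO[Si](c1ccccc1)(c1ccccc1)C(C)(C)C | intermediate
3 | {4-[(tert-butyldiphenylsilyl)oxy]but-1-en-2-yl}lithium | [Li]C(=C)CCO[Si](c1ccccc1)(c1ccccc1)C(C)(C)C | intermediate
4 | 4-[(tert-butyldiphenylsilyl)oxy]-2-methylidenebutan-1-ol | OCC(=C)CCO[Si](c1ccccc1)(c1ccccc1)C(C)(C)C | intermediate
5 | [(2R)-2-{2-[(tert-butyldiphenylsilyl)oxy]ethyl}oxiran-2-yl]methanol | OC[C@]1(CCO[Si](c2ccccc2)(c2ccccc2)C(C)(C)C)CO1 | intermediate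
6 | (2S)-2-{2-[(tert-butyldiphenylsilyl)oxy]ethyl}but-3-ene-1,2-diol | C=C[C@](O)(CO)CCO[Si](c1ccccc1)(c1ccccc1)C(C)(C)C | intermediate
7 | tert-butyl{2-[(4S)-4-ethenyl-2,2-dimethyl-1,3-dioxolan-4-yl]ethoxy}diphenylsilane | C=C[C@]1(COC(C)(C)O1)CCO[Si](c1ccccc1)(c1ccccc1)C(C)(C)C | intermediate
8 | 2-[(4S)-4-ethenyl-2,2-dimethyl-1,3-dioxolan-4-yl]ethan-1-ol | C=C[C@]1(COC(C)(C)O1)CCO | intermediate
9 | [(4S)-4-ethenyl-2,2-dimethyl-1,3-dioxolan-4-yl]acetaldehyde | C=C[C@]1(COC(C)(C)O1)CC=O | intermediate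
10 | [(4R)-2,2-dimethyl-1,3-dioxolan-4-yl]methanol ((R)-solketal) | OC[C@@H]1COC(C)(C)O1 | starting material
11 | (4S)-2,2-dimethyl-1,3-dioxolane-4-carbaldehyde | O=C[C@@H]1COC(C)(C)O1 | intermediate
12 | methyl acrylate | C=CC(=O)OC | starting material
13 | methyl 2-{[(4S)-2,2-dimethyl-1,3-dioxolan-4-yl](hydroxy)methyl}prop-2-enoate (both carbinol epimers) | C=C(C(=O)OC)C(O)[C@@H]1COC(C)(C)O1 | intermediate
14 | methyl (2Z)-2-(bromomethyl)-3-[(4R)-2,2-dimethyl-1,3-dioxolan-4-yl]prop-2-enoate | BrC/C(C(=O)OC)=C\[C@@H]1COC(C)(C)O1 | intermediate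
15 | allylindium dibromide derived from 14 | Br[In](Br)C/C(C(=O)OC)=C\[C@@H]1COC(C)(C)O1 | intermediate
16 | methyl (3R,4R)-3-[(4R)-2,2-dimethyl-1,3-dioxolan-4-yl]-5-[(4S)-4-ethenyl-2,2-dimethyl-1,3-dioxolan-4-yl]-4-hydroxy-2-methylidenepentanoate | C=C[C@]1(COC(C)(C)O1)C[C@@H](O)[C@@H](C(=C)C(=O)OC)[C@@H]1COC(C)(C)O1 | intermediate
17 | (2R)-2-methylbutanoic acid | CC[C@@H](C)C(=O)O | starting material
18 | methyl (3R,4R)-3-[(4R)-2,2-dimethyl-1,3-dioxolan-4-yl]-5-[(4S)-4-ethenyl-2,2-dimethyl-1,3-dioxolan-4-yl]-2-methylidene-4-{[(2R)-2-methylbutanoyl]oxy}pentanoate | C=C[C@]1(COC(C)(C)O1)C[C@@H](OC(=O)[C@H](C)CC)[C@@H](C(=C)C(=O)OC)[C@@H]1COC(C)(C)O1 | intermediate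
19 | methyl (3S,4R,6S)-3-[(1R)-1,2-dihydroxyethyl]-6-hydroxy-6-(hydroxymethyl)-2-methylidene-4-{[(2R)-2-methylbutanoyl]oxy}oct-7-enoate | C=C[C@](O)(CO)C[C@@H](OC(=O)[C@H](C)CC)[C@@H](C(=C)C(=O)OC)[C@@H](O)CO | intermediate
20 | (1R,3S)-3-hydroxy-3-(hydroxymethyl)-1-[(2R,3R)-2-(hydroxymethyl)-4-methylidene-5-oxooxolan-3-yl]pent-4-en-1-yl (2R)-2-methylbutanoate | C=C[C@](O)(CO)C[C@@H](OC(=O)[C@H](C)CC)[C@H]1C(=C)C(=O)O[C@H]1CO | intermediate
21 | (1R)-2-[(4S)-4-ethenyl-2,2-dimethyl-1,3-dioxolan-4-yl]-1-[(2R,3R)-2-(hydroxymethyl)-4-methylidene-5-oxooxolan-3-yl]ethyl (2R)-2-methylbutanoate | C=C[C@]1(COC(C)(C)O1)C[C@@H](OC(=O)[C@H](C)CC)[C@H]1C(=C)C(=O)O[C@H]1CO | intermediate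
22 | (1R)-2-[(4S)-4-ethenyl-2,2-dimethyl-1,3-dioxolan-4-yl]-1-[(2R,3R)-2-(hydroxymethyl)-5-oxo-4-[(phenylsulfanyl)methyl]oxolan-3-yl]ethyl (2R)-2-methylbutanoate (C11 epimers) | C=C[C@]1(COC(C)(C)O1)C[C@@H](OC(=O)[C@H](C)CC)[C@H]1C(CSc2ccccc2)C(=O)O[C@H]1CO | intermediate
23 | (1R)-2-[(4S)-4-ethenyl-2,2-dimethyl-1,3-dioxolan-4-yl]-1-[(2R,3R)-2-formyl-5-oxo-4-[(phenylsulfanyl)methyl]oxolan-3-yl]ethyl (2R)-2-methylbutanoate | C=C[C@]1(COC(C)(C)O1)C[C@@H](OC(=O)[C@H](C)CC)[C@H]1C(CSc2ccccc2)C(=O)O[C@H]1C=O | intermediate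
24 | (1R)-2-[(4S)-4-ethenyl-2,2-dimethyl-1,3-dioxolan-4-yl]-1-[(2R,3R)-2-[(1Z)-2-iodoprop-1-en-1-yl]-5-oxo-4-[(phenylsulfanyl)methyl]oxolan-3-yl]ethyl (2R)-2-methylbutanoate | C=C[C@]1(COC(C)(C)O1)C[C@@H](OC(=O)[C@H](C)CC)[C@H]1C(CSc2ccccc2)C(=O)O[C@H]1/C=C(/C)I | intermediate
25 | 9-BBN adduct of 24 (boron on the terminal carbon C2 of the former vinyl group) | B1(CC[C@]2(COC(C)(C)O2)C[C@@H](OC(=O)[C@H](C)CC)[C@H]2C(CSc3ccccc3)C(=O)O[C@H]2/C=C(/C)I)C2CCCC1CCC2 | intermediate
26 | (4Z,6S,7R,8R,10R)-10,14-(isopropylidenedioxy)-8-[(2R)-2-methylbutanoyloxy]-3-oxo-13-(phenylsulfanyl)-11,13-dihydrogermacr-4-en-6,12-olide (C11 epimers) | c4ccccc4SCC1C(=O)O[C@H]2/C=C(/C)C(=O)CC[C@]3(COC(C)(C)O3)C[C@@H](OC(=O)[C@H](C)CC)[C@@H]12 | intermediate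
27 | S-oxide of 26 | O=S(c4ccccc4)CC1C(=O)O[C@H]2/C=C(/C)C(=O)CC[C@]3(COC(C)(C)O3)C[C@@H](OC(=O)[C@H](C)CC)[C@@H]12 | intermediate
28 | (4Z,6S,7R,8R,10R)-10,14-(isopropylidenedioxy)-8-[(2R)-2-methylbutanoyloxy]-3-oxogermacra-4,11(13)-dien-6,12-olide | C=C1C(=O)O[C@H]2/C=C(/C)C(=O)CC[C@]3(COC(C)(C)O3)C[C@@H](OC(=O)[C@H](C)CC)[C@@H]12 | intermediate
29 | (4Z,6S,7R,8R,10R)-10,14-dihydroxy-8-[(2R)-2-methylbutanoyloxy]-3-oxogermacra-4,11(13)-dien-6,12-olide | C=C1C(=O)O[C@H]2/C=C(/C)C(=O)CC[C@](O)(CO)C[C@@H](OC(=O)[C@H](C)CC)[C@@H]12 | intermediate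
30 | (3S,4Z,6S,7R,8R,10R)-3,10-epoxy-3,14-dihydroxy-8-[(2R)-2-methylbutanoyloxy]germacra-4,11(13)-dien-6,12-olide | C=C1C(=O)O[C@H]2/C=C(/C)[C@]3(O)CC[C@](CO)(C[C@@H](OC(=O)[C@H](C)CC)[C@@H]12)O3 | target

**Summary**
Total steps: 20. Longest linear sequence: 17 (steps 1–7, then 11–20); fragment B takes 3 steps (8–10).

**Steps most likely to fail**

Step 11 (facial selectivity of the Barbier coupling at C7 relative to the dioxolane centre; indium chelation to the dioxolane oxygen or E/Z scrambling of the allylindium could erode it). The fallback sets out from bromide 14 (with aldehyde 9) and comes back at 16. Bromide 14 is converted with B2pin2 and Pd2(dba)3 (PhMe, 50 °C) into the isolated, configurationally stable methyl (2E)-3-[(4R)-2,2-dimethyl-1,3-dioxolan-4-yl]-2-[(4,4,5,5-tetramethyl-1,3,2-dioxaborolan-2-yl)methyl]prop-2-enoate F1 (same alkene geometry as 14; the descriptor changes with the boron substituent). F1 is added to 9 under Sc(OTf)3 catalysis (CH2Cl2, −78 °C). This allylboration runs through a closed, non-chelated chair transition state in which only A(1,3) strain and the alkene geometry decide the C7/C8 outcome, and it gives 16 directly.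

Step 17 (epimerisation of the α-acyloxy aldehyde, loss of thiophenoxide, or low Z selectivity under the basic ylide conditions). The fallback sets out from aldehyde 23 and comes back at 26. Neutral Ramirez olefination (CBr4, PPh3, Zn, CH2Cl2, 0 °C) gives the 1,1-dibromoalkene F2. A trans-selective Negishi methylation (MeZnCl, Pd(t-Bu3P)2, THF, 0 °C) replaces only the bromine trans to C6 and leaves the (Z)-2-bromopropenyl lactone F3. F3 is hydroborated with 9-BBN to the alkylborane F4 and cyclised under the step 18 conditions (bromide in place of iodide) to give 26.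

Step 18 (the proposed new macrocyclisation; possible failures are oligomerisation, CO-free coupling or hydroxycarbonylation of the acyl–palladium). The fallback uses known chemistry, sets out from iodoalkene 24 and comes back at 26. Linear-selective hydroformylation of the C10 vinyl group (Rh(acac)(CO)2, BiPhePhos, CO/H2 1:1, 10 bar, PhMe, 60 °C; the trisubstituted iodoalkene is inert) gives the C3 aldehyde F5. A Nozaki–Hiyama–Kishi macrocyclisation (CrCl2, NiCl2 (cat.), DMSO/THF, 2 mM, rt) adds the alkenyl iodide to the aldehyde and gives the ten-membered allylic alcohol F6 as C3 epimers. Dess–Martin oxidation of F6 gives enone 26.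

**Further compounds**
F1 | step 11 | methyl (2E)-3-[(4R)-2,2-dimethyl-1,3-dioxolan-4-yl]-2-[(4,4,5,5-tetramethyl-1,3,2-dioxaborolan-2-yl)methyl]prop-2-enoate | CC1(C)OB(C/C(C(=O)OC)=C\[C@@H]2COC(C)(C)O2)OC1(C)C
F2 | step 17 | (1R)-1-[(2R,3R)-2-(2,2-dibromoethenyl)-5-oxo-4-[(phenylsulfanyl)methyl]oxolan-3-yl]-2-[(4S)-4-ethenyl-2,2-dimethyl-1,3-dioxolan-4-yl]ethyl (2R)-2-methylbutanoate | C=C[C@]1(COC(C)(C)O1)C[C@@H](OC(=O)[C@H](C)CC)[C@H]1C(CSc2ccccc2)C(=O)O[C@H]1C=C(Br)Br
F3 | step 17 | (1R)-1-[(2R,3R)-2-[(1Z)-2-bromoprop-1-en-1-yl]-5-oxo-4-[(phenylsulfanyl)methyl]oxolan-3-yl]-2-[(4S)-4-ethenyl-2,2-dimethyl-1,3-dioxolan-4-yl]ethyl (2R)-2-methylbutanoate | C=C[C@]1(COC(C)(C)O1)C[C@@H](OC(=O)[C@H](C)CC)[C@H]1C(CSc2ccccc2)C(=O)O[C@H]1/C=C(/C)Br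
F4 | step 17 | 9-BBN adduct of F3 (boron on the terminal carbon of the former vinyl group) | B1(CC[C@]2(COC(C)(C)O2)C[C@@H](OC(=O)[C@H](C)CC)[C@H]2C(CSc3ccccc3)C(=O)O[C@H]2/C=C(/C)Br)C2CCCC1CCC2
F5 | step 18 | C3 aldehyde from hydroformylation of 24 (C10 bears a 3-oxopropyl group) | O=CCC[C@]1(COC(C)(C)O1)C[C@@H](OC(=O)[C@H](C)CC)[C@H]1C(CSc2ccccc2)C(=O)O[C@H]1/C=C(/C)I
F6 | step 18 | (4Z,6S,7R,8R,10R)-3-hydroxy-10,14-(isopropylidenedioxy)-8-[(2R)-2-methylbutanoyloxy]-13-(phenylsulfanyl)-11,13-dihydrogermacr-4-en-6,12-olide (C3 and C11 epimers) | c4ccccc4SCC1C(=O)O[C@H]2/C=C(/C)C(O)CC[C@]3(COC(C)(C)O3)C[C@@H](OC(=O)[C@H](C)CC)[C@@H]12
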